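**Assumption:** (2E)-4,4-dimethoxy-2-methylbut-2-enal and angelic anhydride are taken as purchasable. Carbons are numbered as in farnesane: C1 and C5 carry the two esters, C6/C7 are the ring-fusion carbons (the target is cis-fused), C8 and C10 carry the hydroxyls.

## Retrosynthetic overview

1. Target ⇒ (desilylation, double angeloylation, hydroxyl-directed ketone reduction) a cis-fused hydroazulenone with the C5 ketone and free C1–OH.
2. Seven-membered ring (formed last): one cationic step on a cyclopentenyl δ-silyloxy enal. The Lewis-acid-bound enal (an oxidised farnesyl/nerolidyl allyl cation) is attacked at C1 by C7 of the 6,7-olefin, and the C6 cation is quenched by a 1,2-hydride shift from the silyloxy carbon C5.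
3. Five-membered ring (formed first): C6–C10 closure of an acyclic keto-enal, the same bond the cyclase makes, run with reversed polarity so that oxygen stays on C10.
4. C4–C5 bond: vinylogous aldol of the cyclopentene carbaldehyde with a prenal-derived silyl dienol ether.
5. Acyclic chain: aldol of 3-methylbutan-2-one with a C5 enal acetal.

## Route

**Step 1**
Reactants: 1 3-methylbutan-2-one; 2 (2E)-4,4-dimethoxy-2-methylbut-2-enal
Product: 4 (5R,6E)-5-hydroxy-8,8-dimethoxy-2,6-dimethyloct-6-en-3-one, via enol diisopinocampheylborinate 3 (not isolated)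
Conditions: (−)-Ipc2BCl, Et3N, Et2O, 0 °C; then 2, −78 to −25 °C; H2O2, pH 7 buffer, MeOH
Reagents that add atoms: none
Why: Paterson boron aldol: Ipc2BCl/Et3N enolises the methyl side of 1, and the chiral enol borinate adds to the aldehyde of 2 through a cyclic transition state on the re face to set C8 (5R, about 80–90% ee expected, to be upgraded at crystalline 7); the facial sense of (−)-Ipc2BCl is from memory, and the (+)-reagent is used if it proves opposite.

**Step 2**
Reactants: 4 (5R,6E)-5-hydroxy-8,8-dimethoxy-2,6-dimethyloct-6-en-3-one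
Product: 5 (5R,6E)-5-[(tert-butyldiphenylsilyl)oxy]-8,8-dimethoxy-2,6-dimethyloct-6-en-3-one
Conditions: TBDPSCl, imidazole, 4-(dimethylamino)pyridine (cat.), DMF, 25 °C
Reagents that add atoms: tert-butyl(chloro)diphenylsilane, CC(C)(C)[Si](Cl)(c1ccccc1)c1ccccc1
Why: Standard silyl ether formation; the bulky, weakly donating TBDPS group later shields the α-face of the ring, survives Lewis acid, and is the only group removed at the end.

**Step 3**
Reactants: 5 (5R,6E)-5-[(tert-butyldiphenylsilyl)oxy]-8,8-dimethoxy-2,6-dimethyloct-6-en-3-one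
Product: 7 (3R,5S)-3-[(tert-butyldiphenylsilyl)oxy]-5-hydroxy-2-methyl-5-(propan-2-yl)cyclopent-1-ene-1-carbaldehyde, via keto-enal 6 (not isolated)
Conditions: pyrrolidine (30 mol %), CF3CO2H (30 mol %), H2O (3 equiv), toluene, 25 to 40 °C
Reagents that add atoms: water, O
Why: Proposed new method: the ammonium salt converts the unsaturated acetal into the iminium/dienamine of keto-enal 6, whose α-carbon (C6) adds to the tethered isopropyl ketone (C10) in an intramolecular aldol (Baylis–Hillman-type α-hydroxyalkylation); tautomerisation to the conjugated, hydrogen-bonded tetrasubstituted enal drains the reversible manifold (the γ-methyl adduct can revert), and OTBDPS and isopropyl both sit pseudo-equatorial in the envelope transition state, giving the 3R,5S isomer (OSi and i-Pr cis); closest known chemistry: dienamine-mediated intramolecular Rauhut–Currier cyclisations and amine-catalysed intramolecular aldolisations.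

**Step 4**
Reactants: 8 3-methylbut-2-enal
Product: 9 tert-butyl(dimethyl){[(1E)-3-methylbuta-1,3-dien-1-yl]oxy}silane
Conditions: TBSOTf, Et3N, Et2O, 0 °C
Reagents that add atoms: tert-butyldimethylsilyl trifluoromethanesulfonate, CC(C)(C)[Si](C)(C)OS(=O)(=O)C(F)(F)F
Why: Soft enolisation (γ-deprotonation) of prenal gives the (1E)-silyl dienol ether, the nucleophile for the vinylogous Mukaiyama aldol.

**Step 5**
Reactants: 7 (3R,5S)-3-[(tert-butyldiphenylsilyl)oxy]-5-hydroxy-2-methyl-5-(propan-2-yl)cyclopent-1-ene-1-carbaldehyde; 9 tert-butyl(dimethyl){[(1E)-3-methylbuta-1,3-dien-1-yl]oxy}silane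
Product: 10 (2E,5S)-5-{(3R,5S)-3-[(tert-butyldiphenylsilyl)oxy]-5-hydroxy-2-methyl-5-(propan-2-yl)cyclopent-1-en-1-yl}-5-hydroxy-3-methylpent-2-enal
Conditions: (R)-4-(1H-indol-3-ylmethyl)-2-phenyl-3-tosyl-1,3,2-oxazaborolidin-5-one (30 mol %), i-PrOH, EtCN, −78 °C
Reagents that add atoms: none
Why: Vinylogous Mukaiyama aldol: the Lewis-acid-bound aldehyde of 7 is attacked by the γ-carbon of 9 (γ-selective, E-enal) and the D-tryptophan-derived oxazaborolidinone directs si-face attack to set C5 as S (the L-tryptophan catalyst is used if the sense is reversed); i-PrOH takes up the silyl group.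

**Step 6**
Reactants: 10 (2E,5S)-5-{(3R,5S)-3-[(tert-butyldiphenylsilyl)oxy]-5-hydroxy-2-methyl-5-(propan-2-yl)cyclopent-1-en-1-yl}-5-hydroxy-3-methylpent-2-enal
Product: 11 (2E,5S)-5-{(3R,5S)-3-[(tert-butyldiphenylsilyl)oxy]-5-hydroxy-2-methyl-5-(propan-2-yl)cyclopent-1-en-1-yl}-3-methyl-5-[(triethylsilyl)oxy]pent-2-enal
Conditions: Et3SiCl, imidazole, CH2Cl2, 0 °C
Reagents that add atoms: chlorotriethylsilane, CC[Si](Cl)(CC)CC
Why: Selective silylation of the secondary allylic hydroxyl (the tertiary one is inert) gives the silyloxy carbinol needed as the terminating donor of the next step.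

**Step 7**
Reactants: 11 (2E,5S)-5-{(3R,5S)-3-[(tert-butyldiphenylsilyl)oxy]-5-hydroxy-2-methyl-5-(propan-2-yl)cyclopent-1-en-1-yl}-3-methyl-5-[(triethylsilyl)oxy]pent-2-enal
Product: 13 (1R,3S,3aS,8R,8aS)-1-[(tert-butyldiphenylsilyl)oxy]-3,8-dihydroxy-6,8a-dimethyl-3-(propan-2-yl)-2,3,3a,5,8,8a-hexahydroazulen-4(1H)-one, via 2Z-enal 12 (not isolated)
Conditions: SnCl4 (1.5 equiv, promoter), 2,6-di-tert-butyl-4-methylpyridine, CH2Cl2, −78 to −30 °C; aq. NaHCO3
Reagents that add atoms: none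
Why: Proposed new method: Prins cyclisation/1,2-hydride shift (Prins–pinacol): SnCl4 turns the enal into a hydroxyallyl cation whose 2E and 2Z forms interconvert by rotation about C2–C3 (as farnesyl and nerolidyl do in the biosynthesis); the 2Z form is attacked at C1 by C7 of the tetrasubstituted 6,7-olefin anti to the C8 OTBDPS group (setting the C7 quaternary centre and, with the tin-bound oxygen anti to the C7 methyl, C1), and the tertiary C6 cation is quenched by suprafacial 1,2-shift of H5 (α-face, fixed by 5S) to give the ketone and the cis ring fusion; a 6-exo spiro cation, if formed, can revert or ring-expand by 1,2-shift of C1 to the same C6 cation; closest known chemistry: Overman's carbocycle-forming Prins–pinacol reactions and Lewis-acid carbonyl–ene cyclisations of citral-type enals.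

**Step 8**
Reactants: 13 (1R,3S,3aS,8R,8aS)-1-[(tert-butyldiphenylsilyl)oxy]-3,8-dihydroxy-6,8a-dimethyl-3-(propan-2-yl)-2,3,3a,5,8,8a-hexahydroazulen-4(1H)-one
Product: 14 (1R,3S,3aR,4R,8R,8aS)-1-[(tert-butyldiphenylsilyl)oxy]-6,8a-dimethyl-3-(propan-2-yl)-1,2,3,3a,4,5,8,8a-octahydroazulene-3,4,8-triol
Conditions: Me4NBH(OAc)3, MeCN/AcOH, −30 °C
Reagents that add atoms: none
Why: Evans–Saksena hydroxyl-directed reduction: the β-oriented C10 hydroxyl binds the borohydride and delivers hydride to the β-face of the C5 ketone, giving the α (4R) alcohol anti to the tertiary hydroxyl; the mild acidic medium avoids retro-aldol and olefin migration.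

**Step 9**
Reactants: 14 (1R,3S,3aR,4R,8R,8aS)-1-[(tert-butyldiphenylsilyl)oxy]-6,8a-dimethyl-3-(propan-2-yl)-1,2,3,3a,4,5,8,8a-octahydroazulene-3,4,8-triol; 15 (2Z)-2-methylbut-2-enoic anhydride
Product: 16 (1R,3S,3aR,4R,8R,8aS)-1-[(tert-butyldiphenylsilyl)oxy]-3-hydroxy-6,8a-dimethyl-3-(propan-2-yl)-1,2,3,3a,4,5,8,8a-octahydroazulene-4,8-diyl bis[(2Z)-2-methylbut-2-enoate]
Conditions: LiN(SiMe3)2 (2.2 equiv), THF, −78 °C; then 15 (2.5 equiv), −78 to 0 °C
Reagents that add atoms: none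
Why: Acylation of the two secondary lithium alkoxides by the anhydride; low-temperature alkoxide acylation avoids Z-to-E (angelate to tiglate) isomerisation, and the tertiary hydroxyl is too hindered to react.

**Step 10**
Reactants: 16 (1R,3S,3aR,4R,8R,8aS)-1-[(tert-butyldiphenylsilyl)oxy]-3-hydroxy-6,8a-dimethyl-3-(propan-2-yl)-1,2,3,3a,4,5,8,8a-octahydroazulene-4,8-diyl bis[(2Z)-2-methylbut-2-enoate]
Product: 17 (1R,3S,3aR,4R,8R,8aR)-1,3-dihydroxy-6,8a-dimethyl-3-(propan-2-yl)-1,2,3,3a,4,5,8,8a-octahydroazulene-4,8-diyl bis[(2Z)-2-methylbut-2-enoate]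
Conditions: HF·pyridine, pyridine/THF, 0 to 25 °C
Reagents that add atoms: none
Why: Fluoride cleavage of the silyl ether under acidic, non-nucleophilic conditions that leave the angelates, the allylic ester and the tertiary alcohol untouched and do not promote acyl migration.

## Compound list

1 | 3-methylbutan-2-one | CC(C)C(C)=O | starting material
2 | (2E)-4,4-dimethoxy-2-methylbut-2-enal | COC(OC)/C=C(\C)C=O | starting material
3 | 3-methylbut-1-en-2-yl di[(−)-isopinocampheyl]borinate (enol borinate of 1) | C=C(C(C)C)OB([C@@H]1C[C@@H]2C[C@H]([C@H]1C)C2(C)C)[C@@H]1C[C@@H]2C[C@H]([C@H]1C)C2(C)C | intermediate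
4 | (5R,6E)-5-hydroxy-8,8-dimethoxy-2,6-dimethyloct-6-en-3-one | COC(OC)/C=C(\C)[C@H](O)CC(=O)C(C)C | intermediate
5 | (5R,6E)-5-[(tert-butyldiphenylsilyl)oxy]-8,8-dimethoxy-2,6-dimethyloct-6-en-3-one | COC(OC)/C=C(\C)[C@H](O[Si](c1ccccc1)(c1ccccc1)C(C)(C)C)CC(=O)C(C)C | intermediate
6 | (2E,4R)-4-[(tert-butyldiphenylsilyl)oxy]-3,7-dimethyl-6-oxooct-2-enal | O=C/C=C(\C)[C@H](O[Si](c1ccccc1)(c1ccccc1)C(C)(C)C)CC(=O)C(C)C | intermediate
7 | (3R,5S)-3-[(tert-butyldiphenylsilyl)oxy]-5-hydroxy-2-methyl-5-(propan-2-yl)cyclopent-1-ene-1-carbaldehyde | O=CC1=C(C)[C@H](O[Si](c2ccccc2)(c2ccccc2)C(C)(C)C)C[C@]1(O)C(C)C | intermediate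
8 | 3-methylbut-2-enal | CC(C)=CC=O | starting material
9 | tert-butyl(dimethyl){[(1E)-3-methylbuta-1,3-dien-1-yl]oxy}silane | CC(=C)/C=C/O[Si](C)(C)C(C)(C)C | intermediate
10 | (2E,5S)-5-{(3R,5S)-3-[(tert-butyldiphenylsilyl)oxy]-5-hydroxy-2-methyl-5-(propan-2-yl)cyclopent-1-en-1-yl}-5-hydroxy-3-methylpent-2-enal | O=C/C=C(\C)C[C@H](O)C1=C(C)[C@H](O[Si](c2ccccc2)(c2ccccc2)C(C)(C)C)C[C@]1(O)C(C)C | intermediate
11 | (2E,5S)-5-{(3R,5S)-3-[(tert-butyldiphenylsilyl)oxy]-5-hydroxy-2-methyl-5-(propan-2-yl)cyclopent-1-en-1-yl}-3-methyl-5-[(triethylsilyl)oxy]pent-2-enal | O=C/C=C(\C)C[C@H](O[Si](CC)(CC)CC)C1=C(C)[C@H](O[Si](c2ccccc2)(c2ccccc2)C(C)(C)C)C[C@]1(O)C(C)C | intermediate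
12 | (2Z,5S)-5-{(3R,5S)-3-[(tert-butyldiphenylsilyl)oxy]-5-hydroxy-2-methyl-5-(propan-2-yl)cyclopent-1-en-1-yl}-3-methyl-5-[(triethylsilyl)oxy]pent-2-enal | O=C/C=C(/C)C[C@H](O[Si](CC)(CC)CC)C1=C(C)[C@H](O[Si](c2ccccc2)(c2ccccc2)C(C)(C)C)C[C@]1(O)C(C)C | intermediate
13 | (1R,3S,3aS,8R,8aS)-1-[(tert-butyldiphenylsilyl)oxy]-3,8-dihydroxy-6,8a-dimethyl-3-(propan-2-yl)-2,3,3a,5,8,8a-hexahydroazulen-4(1H)-one (cis-fused) | O=C1CC(C)=C[C@@H](O)[C@@]2(C)[C@H](O[Si](c3ccccc3)(c3ccccc3)C(C)(C)C)C[C@](O)(C(C)C)[C@@H]12 | intermediate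
14 | (1R,3S,3aR,4R,8R,8aS)-1-[(tert-butyldiphenylsilyl)oxy]-6,8a-dimethyl-3-(propan-2-yl)-1,2,3,3a,4,5,8,8a-octahydroazulene-3,4,8-triol | O[C@@H]1CC(C)=C[C@@H](O)[C@@]2(C)[C@H](O[Si](c3ccccc3)(c3ccccc3)C(C)(C)C)C[C@](O)(C(C)C)[C@@H]12 | intermediate
15 | (2Z)-2-methylbut-2-enoic anhydride (angelic anhydride) | C/C=C(/C)C(=O)OC(=O)/C(C)=C\C | starting material
16 | (1R,3S,3aR,4R,8R,8aS)-1-[(tert-butyldiphenylsilyl)oxy]-3-hydroxy-6,8a-dimethyl-3-(propan-2-yl)-1,2,3,3a,4,5,8,8a-octahydroazulene-4,8-diyl bis[(2Z)-2-methylbut-2-enoate] | C/C=C(/C)C(=O)O[C@@H]1CC(C)=C[C@@H](OC(=O)/C(C)=C\C)[C@@]2(C)[C@H](O[Si](c3ccccc3)(c3ccccc3)C(C)(C)C)C[C@](O)(C(C)C)[C@@H]12 | intermediate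
17 | (1R,3S,3aR,4R,8R,8aR)-1,3-dihydroxy-6,8a-dimethyl-3-(propan-2-yl)-1,2,3,3a,4,5,8,8a-octahydroazulene-4,8-diyl bis[(2Z)-2-methylbut-2-enoate] | C/C=C(/C)C(=O)O[C@@H]1CC(C)=C[C@@H](OC(=O)/C(C)=C\C)[C@@]2(C)[C@H](O)C[C@](O)(C(C)C)[C@@H]12 | target

## Step count and risks

Total steps: 10. Longest linear sequence: 9 (steps 1, 2, 3, 5, 6, 7, 8, 9, 10).

**Step 7 (most likely to fail).** Three things can go wrong: the cation may close 6-exo at C6 to the spiro skeleton instead of 7-endo at C7; the C6 cation may be quenched by 1,2-shift of the α-oriented isopropyl group from the C10 carbinol instead of H5; and the tertiary allylic alcohol may ionise. Fallback, setting out from 10 and returning at 14: methyl chloroformate and pyridine give the C5 methyl carbonate F1; Pd(PPh3)4-catalysed silylation with Me3SiSiMe3 gives the C5 allylsilane F2; SnCl4 then closes the ring by a silicon-directed Hosomi–Sakurai attack of C7 on the aldehyde, which cannot give the spiro isomer or a long-lived C6 cation, to give the cycloheptadienol F3 with a 5,6-olefin; hydroboration–oxidation (BH3·SMe2; H2O2, NaOH) of that olefin on the α-face puts back O5 and H6 cis and gives 14. The face selectivity of this hydroboration is not secured and would have to be checked.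

**Step 3.** The dienamine can also attack through its γ-methyl carbon, which likewise gives a five-membered ring, and the 1,3-induction from C8 to C10 is unproven. Fallback, setting out from 5 and returning at 7: hydrolyse 5 (pyridinium p-toluenesulfonate, wet acetone) to isolated 6; Me2AlSPh adds thiolate to C7 and the aluminium enolate at C6 closes onto the ketone (tandem Michael–aldol, no γ-pathway) to give the β-phenylthio aldehyde F4; mCPBA gives the sulfoxide F5, which on warming eliminates benzenesulfenic acid towards the aldehyde to give 7.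

**Step 5.** The acceptor is a hindered tetrasubstituted enal with a free tertiary hydroxyl next to it, and C5 must be set by the catalyst. Fallback, setting out from 7 and returning at 11: a SiCl4/chiral bisphosphoramide-catalysed vinylogous aldol with the trimethylsilyl ketene acetal of ethyl 3-methylbut-2-enoate gives the hydroxy enoate F6; Et3SiCl and imidazole give the triethylsilyl ether F7; i-Bu2AlH gives the allylic alcohol F8; MnO2 oxidation gives 11.

## Further compounds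

F1 | step 7 | (2E,5S)-5-{(3R,5S)-3-[(tert-butyldiphenylsilyl)oxy]-5-hydroxy-2-methyl-5-(propan-2-yl)cyclopent-1-en-1-yl}-5-[(methoxycarbonyl)oxy]-3-methylpent-2-enal | O=C/C=C(\C)C[C@H](OC(=O)OC)C1=C(C)[C@H](O[Si](c2ccccc2)(c2ccccc2)C(C)(C)C)C[C@]1(O)C(C)C
F2 | step 7 | (2E)-5-{(3R,5S)-3-[(tert-butyldiphenylsilyl)oxy]-5-hydroxy-2-methyl-5-(propan-2-yl)cyclopent-1-en-1-yl}-3-methyl-5-(trimethylsilyl)pent-2-enal (both C5 epimers) | O=C/C=C(\C)CC([Si](C)(C)C)C1=C(C)[C@H](O[Si](c2ccccc2)(c2ccccc2)C(C)(C)C)C[C@]1(O)C(C)C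
F3 | step 7 | (1R,3S,8R,8aS)-1-[(tert-butyldiphenylsilyl)oxy]-6,8a-dimethyl-3-(propan-2-yl)-1,2,3,5,8,8a-hexahydroazulene-3,8-diol | O[C@@H]1C=C(C)CC=C2[C@@](O)(C(C)C)C[C@@H](O[Si](c3ccccc3)(c3ccccc3)C(C)(C)C)[C@]12C
F4 | step 3 | (3R,5S)-3-[(tert-butyldiphenylsilyl)oxy]-5-hydroxy-2-methyl-2-(phenylsulfanyl)-5-(propan-2-yl)cyclopentane-1-carbaldehyde (mixture at C1 and C2) | O=CC1C(C)(Sc2ccccc2)[C@H](O[Si](c2ccccc2)(c2ccccc2)C(C)(C)C)C[C@]1(O)C(C)C
F5 | step 3 | (3R,5S)-2-(benzenesulfinyl)-3-[(tert-butyldiphenylsilyl)oxy]-5-hydroxy-2-methyl-5-(propan-2-yl)cyclopentane-1-carbaldehyde (mixture at C1, C2 and sulfur) | O=CC1C(C)(S(=O)c2ccccc2)[C@H](O[Si](c2ccccc2)(c2ccccc2)C(C)(C)C)C[C@]1(O)C(C)C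
F6 | step 5 | ethyl (2E,5S)-5-{(3R,5S)-3-[(tert-butyldiphenylsilyl)oxy]-5-hydroxy-2-methyl-5-(propan-2-yl)cyclopent-1-en-1-yl}-5-hydroxy-3-methylpent-2-enoate | CCOC(=O)/C=C(\C)C[C@H](O)C1=C(C)[C@H](O[Si](c2ccccc2)(c2ccccc2)C(C)(C)C)C[C@]1(O)C(C)C
F7 | step 5 | ethyl (2E,5S)-5-{(3R,5S)-3-[(tert-butyldiphenylsilyl)oxy]-5-hydroxy-2-methyl-5-(propan-2-yl)cyclopent-1-en-1-yl}-3-methyl-5-[(triethylsilyl)oxy]pent-2-enoate | CCOC(=O)/C=C(\C)C[C@H](O[Si](CC)(CC)CC)C1=C(C)[C@H](O[Si](c2ccccc2)(c2ccccc2)C(C)(C)C)C[C@]1(O)C(C)C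
F8 | step 5 | (2E,5S)-5-{(3R,5S)-3-[(tert-butyldiphenylsilyl)oxy]-5-hydroxy-2-methyl-5-(propan-2-yl)cyclopent-1-en-1-yl}-3-methyl-5-[(triethylsilyl)oxy]pent-2-en-1-ol | OC/C=C(\C)C[C@H](O[Si](CC)(CC)CC)C1=C(C)[C@H](O[Si](c2ccccc2)(c2ccccc2)C(C)(C)C)C[C@]1(O)C(C)C
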